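## Retrosynthetic overview

1. Luzonoid A ⇐ 1,2-reduction of a C11 aldehyde in the last step; before that, acylation at O1 (isovalerate) and O7 (p-coumarate) of aglycone 24 (C1 lactol, C3=C4–C11HO).
2. 24 ⇐ acetal/enol-ether transposition of cycloadduct 20 (acetal at C3, enol ether C1=C9): loss of EtOH to the C3=C4 enol ether, formylation at C4, then hydration at C1/C9.
3. 20 ⇐ hetero-Diels–Alder. The strategy rests on the fact that C5, C9, C1 and the oxygen on C1 (O2) are the enal O=C1–C9=C5 of a cyclopent-1-enecarbaldehyde, so ring O2–C1–C9–C5–C4–C3 closes when ethyl vinyl ether (C3, C4) adds to enal 18 anti to O7 and C10.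
4. 18 ⇐ ring-closing metathesis (C9=C5) of a diene assembled from L-erythrulose (C6, C7, C8, C10), a 2-metallated allyl ether (C9, C1; chelation-controlled addition sets C8) and a vinyl group (C5).
5. Ring order: cyclopentene (step 8), then dihydropyran (step 13).

Key step: step 13

Iridoid numbering is used throughout (C1 acetal carbon, O2, C3, C4, C5/C9 ring fusion, C6, C7, C8, C10 on C8, C11 on C4; β is the face of H5 and H9 in the target).

Remark on the chemistry: O7 and O10 are bridged as a di-tert-butylsilylene, because acetone would be expected to ketalise the 8,10-diol instead and a silylene can be removed by fluoride. C11 enters as an aldehyde, which keeps the C3=C4 enol ether deactivated until the last step and makes the only hydride reduction the final one.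

## Route

Step 1
Reactants: 1 L-erythrulose
Product: 2 3,4-O-isopropylidene-L-erythrulose, (4S)-dioxolane
Conditions: Me2C(OMe)2, acetone, TsOH·H2O (cat.), 0 °C → rt
Reagents that add atoms: 2,2-dimethoxypropane, COC(C)(C)OC
Why: Acid-catalysed transketalisation should close the five-membered dioxolane on the vicinal 3,4-diol and leave the stereocentre (later C7) untouched.

Step 2
Reactants: 2 3,4-O-isopropylidene-L-erythrulose
Product: 3 1-O-(tert-butyldiphenylsilyl)-3,4-O-isopropylidene-L-erythrulose
Conditions: TBDPSCl, imidazole, DMF, 0 °C → rt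
Reagents that add atoms: tert-butyldiphenylsilyl chloride, CC(C)(C)[Si](Cl)(c1ccccc1)c1ccccc1
Why: Silylation of the only free (primary) hydroxyl gives a bulky, non-chelating ether on the later O10, so the dioxolane oxygen on C7 is the only chelation site in step 4.

Step 3
Reactants: 4 2,3-dibromoprop-1-ene
Product: 5 2-bromoallyl 4-methoxybenzyl (PMB) ether
Conditions: 4-MeOC6H4CH2OH, NaH, THF, 0 °C → rt
Reagents that add atoms: 4-methoxybenzyl alcohol, COc1ccc(CO)cc1
Why: Williamson etherification at the allylic bromide (SN2), the vinylic bromide being inert to the alkoxide.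

Step 4
Reactants: 5 2-bromoallyl PMB ether; 3 silylated erythrulose acetonide
Product: 8 (7S,8R)-tertiary alcohol 1-(TBDPS-oxy)-2-[(4S)-2,2-dimethyl-1,3-dioxolan-4-yl]-3-[(PMB-oxy)methyl]but-3-en-2-ol, via alkenyllithium 6 (not isolated), via alkenylmagnesium bromide 7 (not isolated)
Conditions: t-BuLi (2 equiv), Et2O, −78 °C; MgBr2·OEt2; then 3, Et2O/CH2Cl2, −78 °C
Reagents that add atoms: none
Why: Bromine–lithium exchange, transmetallation and Cram-chelate addition, in which magnesium bridges the ketone oxygen and the dioxolane oxygen on C7 so that the alkenyl group (C9, C1) enters on the side of H7 and sets C8 with 8-OH trans to 7-O on the later ring.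

Step 5
Reactants: 8 tertiary alcohol
Product: 9 (7S,8R)-triol, 4-(TBDPS-oxy)-3-[3-(PMB-oxy)prop-1-en-2-yl]butane-1,2,3-triol
Conditions: AcOH/H2O (4:1), 40 °C
Reagents that add atoms: none
Why: Mild acid hydrolysis of the terminal ketal, to which the TBDPS ether, the PMB ether and the oxygen-flanked tertiary allylic alcohol should be stable.

Step 6
Reactants: 9 triol
Product: 10 primary (C6) p-toluenesulfonate of 9, with 7-OH and 8-OH free
Conditions: TsCl, Et3N, Bu2SnO (cat.), CH2Cl2, 0 °C → rt
Reagents that add atoms: p-toluenesulfonyl chloride, Cc1ccc(cc1)S(Cl)(=O)=O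
Why: Stannylene-catalysed sulfonylation of a 1,2-diol is selective for the primary hydroxyl over the secondary and tertiary ones.

Step 7
Reactants: 10 primary tosylate
Product: 12 (7S,8R)-homoallylic diol 1-(TBDPS-oxy)-2-[3-(PMB-oxy)prop-1-en-2-yl]hex-5-ene-2,3-diol, via terminal epoxide 11 (not isolated)
Conditions: CH2=CHMgBr (5 equiv), CuI (20 mol%), THF, −40 → 0 °C
Reagents that add atoms: vinylmagnesium bromide, C=C[Mg]Br
Why: The magnesium alkoxide on O7 closes the terminal epoxide (3-exo-tet, C7–O bond untouched) and the vinyl cuprate opens it at the unsubstituted C6, which brings in C5.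

Step 8
Reactants: 12 diene diol
Product: 13 (7S,8R)-cyclopentene diol, 1-[(TBDPS-oxy)methyl]-5-[(PMB-oxy)methyl]cyclopent-4-ene-1,2-diol
Conditions: second-generation Grubbs catalyst (H2IMes)(PCy3)Cl2Ru=CHPh (5 mol%), CH2Cl2, 40 °C
Reagents that add atoms: none
Why: Ring-closing metathesis of the vinyl group with the 1,1-disubstituted alkene closes the five-membered ring at C9=C5 with loss of ethene, a closure that tolerates free allylic hydroxyls.

Step 9
Reactants: 13 cyclopentene diol
Product: 14 (7S,8R)-triol, 1-(hydroxymethyl)-5-[(PMB-oxy)methyl]cyclopent-4-ene-1,2-diol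
Conditions: Bu4NF, THF, 0 °C → rt
Reagents that add atoms: none
Why: Fluoride cleaves the silyl ether on O10 and leaves the PMB ether intact.

Step 10
Reactants: 14 triol
Product: 16 7,10-O-(di-tert-butylsilylene)-8-O-trimethylsilyl-1-O-PMB cyclopentene, via silylene alcohol 15 (not isolated)
Conditions: tBu2Si(OTf)2, 2,6-lutidine, CH2Cl2, 0 °C; then Me3SiOTf, −78 → 0 °C
Reagents that add atoms: di-tert-butylsilyl bis(trifluoromethanesulfonate), CC(C)(C)[Si](OS(=O)(=O)C(F)(F)F)(OS(=O)(=O)C(F)(F)F)C(C)(C)C; trimethylsilyl trifluoromethanesulfonate, C[Si](C)(C)OS(=O)(=O)C(F)(F)F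
Why: The bis-triflate bridges the primary O10 and the cis secondary O7 as a six-membered dioxasilinane in preference to a strained five-membered ring through the tertiary O8, and the silyl triflate then caps the tertiary 8-OH with the smallest silyl group.

Step 11
Reactants: 16 PMB ether
Product: 17 allylic alcohol (C1 hydroxymethyl on C9), with 7,10-silylene and 8-OSiMe3
Conditions: DDQ, CH2Cl2/pH 7 phosphate buffer, 0 °C
Reagents that add atoms: none
Why: Oxidative PMB cleavage through the benzylic oxocarbenium ion, buffered so that the silyl ethers survive, and run with O8 already capped so that no cyclic p-methoxybenzylidene acetal can form.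

Step 12
Reactants: 17 allylic alcohol
Product: 18 (7S,8R)-cyclopent-1-enecarbaldehyde with 7,10-O-(di-tert-butylsilylene) on the β face and 8-OSiMe3 on the α face
Conditions: MnO2, CH2Cl2, rt
Reagents that add atoms: none
Why: Manganese dioxide oxidises the primary allylic alcohol to the conjugated aldehyde under neutral conditions that spare both silyl groups.

Step 13
Reactants: 18 cyclopent-1-enecarbaldehyde; 19 ethyl vinyl ether
Product: 20 (3R,5R,7S,8R)-3-ethoxy-3,4-dihydropyran fused at C5–C9, with enol ether C1=C9, H5 β and 3-OEt α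
Conditions: Eu(fod)3 (10 mol%), neat CH2=CHOEt (20 equiv), rt → 45 °C, sealed tube
Reagents that add atoms: none
Why: Eu(fod)3 binds the aldehyde oxygen of the s-cis enal O2=C1–C9=C5 and lowers its LUMO, and the vinyl ether adds in a concerted, asynchronous inverse-demand [4+2] cycloaddition in which its nucleophilic CH2 (C4) bonds to C5 ahead of O2–C3. The closest known reaction is the lanthanide-fod-catalysed hetero-Diels–Alder reaction of cyclopent-1-enecarbaldehydes with ethyl vinyl ether. The six-membered dihydropyran closes by cycloaddition, both ring bonds (C4–C5 and O2–C3) forming in the one step, fused to the cyclopentene at C5–C9. C5 is set by approach of the dienophile to the α face, anti to the cis-fused dioxasilinane that holds O7, C10 and the tert-butyl groups on the β face, and C3 is set by the endo position of the ethoxy group (this centre is erased in step 14). The step needs regioselectivity, which the polarity of enal and vinyl ether fixes, and facial selectivity, which the β silylene should secure; the α substituent on C8 is kept as the small, non-chelating OSiMe3, which also prevents a europium chelate that would hold the enal s-trans.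

Step 14
Reactants: 20 cycloadduct
Product: 21 4H-pyran with enol ethers C1=C9 and C3=C4, H5 β
Conditions: Me3SiOTf, iPr2NEt, CH2Cl2, −78 → −20 °C
Reagents that add atoms: none
Why: Silyl-triflate/amine conversion of an acetal into an enol ether, in which the more basic ethoxy oxygen is silylated and leaves, and the amine removes H4, the only β-hydrogen of the C3 oxocarbenium ion.

Step 15
Reactants: 21 4H-pyran
Product: 23 4-formyl-4H-pyran (C11 aldehyde on C4 with C1=C9 retained), via iminium chloride 22 (not isolated)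
Conditions: [Me2N=CHCl]Cl, 2,6-lutidine, CH2Cl2, 0 °C; then H2O, 0 °C
Reagents that add atoms: (chloromethylene)dimethyliminium chloride, C[N+](C)=CCl.[Cl-]; water, O
Why: Vilsmeier–Haack formylation of a cyclic enol ether (as practised on glycals) should occur at the unhindered C4, because C9 of the other enol ether is fully substituted and flanked by the quaternary C8, and the new formyl group deactivates the C3=C4 enol ether.

Step 16
Reactants: 23 4-formyl-4H-pyran
Product: 24 (1R,5S,7S,8R,9S)-lactol: 1β-OH, H9 β, C3=C4–C11HO, 8α-OH free, 7,10-silylene retained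
Conditions: AcOH/THF/H2O (3:1:1), rt
Reagents that add atoms: water, O
Why: Mild acid hydration should either protonate C9 of the C1=C9 enol ether or add water at C3 and open the ring, and the C1 aldehyde/formyl-enol tautomers should reclose to the one form with a conjugated enol ether, the C1 lactol, with C9 and C1 equilibrating through ring-chain tautomerism to the cis fusion and the β-hydroxyl as in genipin-type aglycones and with the tertiary trimethylsilyl ether hydrolysed along the way.

Step 17
Reactants: 24 lactol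
Product: 25 (1S,5S,7S,8R,9S)-1β-O-isovaleryl 4-formyl aglycone with 7,10-silylene and free 8-OH
Conditions: Me2CHCH2COCl, pyridine, CH2Cl2, −20 → 0 °C
Reagents that add atoms: 3-methylbutanoyl chloride, CC(C)CC(Cl)=O
Why: O-Acylation of the lactol hydroxyl, the only unhindered hydroxyl since 8-OH is tertiary, should proceed with retention at C1 and give the 1β ester, as in acylations of genipin-type lactols.

Step 18
Reactants: 25 silylene ester
Product: 26 7,8,10-triol with 1β-O-isovaleryl and C11 aldehyde
Conditions: HF·pyridine, pyridine, THF, 0 °C → rt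
Reagents that add atoms: none
Why: Buffered fluoride cleaves the dioxasilinane, while the acyloxy acetal and the vinylogous formate are not attacked under these non-basic conditions.

Step 19
Reactants: 26 triol
Product: 27 10-O-TBS ether with 7-OH and 8-OH free
Conditions: TBSCl, imidazole, DMF, 0 °C
Reagents that add atoms: tert-butyldimethylsilyl chloride, CC(C)(C)[Si](C)(C)Cl
Why: The primary O10 is silylated in preference to the secondary O7, which is flanked by the quaternary C8, and to the tertiary O8.

Step 20
Reactants: 28 p-coumaric acid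
Product: 30 (E)-4-(tert-butyldimethylsilyloxy)cinnamic acid, via bis-silyl derivative 29 (not isolated)
Conditions: TBSCl (2.5 equiv), imidazole, DMF, rt; then AcOH/THF/H2O (3:1:1), rt
Reagents that add atoms: tert-butyldimethylsilyl chloride, CC(C)(C)[Si](C)(C)Cl
Why: Both acidic hydroxyls are silylated and the much more labile silyl ester alone is hydrolysed by aqueous acetic acid, which leaves the aryl silyl ether.

Step 21
Reactants: 30 silylated coumaric acid; 27 10-O-TBS alcohol
Product: 32 7-O-[(E)-4-(TBS-oxy)cinnamoyl] 10-O-TBS 1β-O-isovaleryl 4-formyl aglycone, via mixed anhydride 31 (not isolated)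
Conditions: 2,4,6-Cl3C6H2COCl, Et3N, THF, rt; then 27, DMAP, toluene, rt
Reagents that add atoms: none
Why: Yamaguchi esterification through the mixed anhydride acylates the hindered secondary 7-OH with retention (C7–O bond untouched), the tertiary 8-OH being unreactive.

Step 22
Reactants: 32 bis-silyl ether
Product: 33 11-oxo-luzonoid A (free 10-OH, 8-OH and phenol; C11 aldehyde)
Conditions: HF·pyridine, pyridine, THF, 0 °C → rt
Reagents that add atoms: none
Why: Fluoride removes the primary and the aryl silyl ethers while the enol ether is still protected against acid by conjugation with the C11 aldehyde.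

Step 23
Reactants: 33 11-oxo-luzonoid A
Product: 34 luzonoid A
Conditions: NaBH4, CeCl3·7H2O, MeOH/THF, −78 °C
Reagents that add atoms: none
Why: Luche 1,2-reduction of the β-alkoxy enal (as in the reduction of 2-formyl glycals to 2-hydroxymethyl glycals) should be selective for the aldehyde over the coumarate and the acyloxy acetal at low temperature.

## Compound list

1 | L-erythrulose, (3S)-1,3,4-trihydroxybutan-2-one | OC[C@H](O)C(=O)CO | starting material
2 | 3,4-O-isopropylidene-L-erythrulose, 1-[(4S)-2,2-dimethyl-1,3-dioxolan-4-yl]-2-hydroxyethanone | OCC(=O)[C@@H]1COC(C)(C)O1 | intermediate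
3 | 1-O-(tert-butyldiphenylsilyl)-3,4-O-isopropylidene-L-erythrulose | CC(C)(C)[Si](c1ccccc1)(c1ccccc1)OCC(=O)[C@@H]1COC(C)(C)O1 | intermediate
4 | 2,3-dibromoprop-1-ene | BrCC(Br)=C | starting material
5 | 2-bromoallyl 4-methoxybenzyl ether | C=C(Br)COCc1ccc(OC)cc1 | intermediate
6 | [3-(4-methoxybenzyloxy)prop-1-en-2-yl]lithium (formed in the flask) | [Li]C(=C)COCc1ccc(OC)cc1 | intermediate
7 | [3-(4-methoxybenzyloxy)prop-1-en-2-yl]magnesium bromide (formed in the flask) | Br[Mg]C(=C)COCc1ccc(OC)cc1 | intermediate
8 | (2R)-1-(TBDPS-oxy)-2-[(4S)-2,2-dimethyl-1,3-dioxolan-4-yl]-3-[(PMB-oxy)methyl]but-3-en-2-ol (7S,8R) | C=C(COCc1ccc(OC)cc1)[C@@](O)(CO[Si](c1ccccc1)(c1ccccc1)C(C)(C)C)[C@@H]1COC(C)(C)O1 | intermediate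
9 | (2S,3R)-4-(TBDPS-oxy)-3-[3-(PMB-oxy)prop-1-en-2-yl]butane-1,2,3-triol | C=C(COCc1ccc(OC)cc1)[C@@](O)(CO[Si](c1ccccc1)(c1ccccc1)C(C)(C)C)[C@@H](O)CO | intermediate
10 | primary (C6) 4-methylbenzenesulfonate of 9 | C=C(COCc1ccc(OC)cc1)[C@@](O)(CO[Si](c1ccccc1)(c1ccccc1)C(C)(C)C)[C@@H](O)COS(=O)(=O)c1ccc(C)cc1 | intermediate
11 | (2R)-1-(TBDPS-oxy)-2-[(2S)-oxiran-2-yl]-3-[(PMB-oxy)methyl]but-3-en-2-ol (formed in the flask) | C=C(COCc1ccc(OC)cc1)[C@@](O)(CO[Si](c1ccccc1)(c1ccccc1)C(C)(C)C)[C@@H]1CO1 | intermediate
12 | (2R,3S)-1-(TBDPS-oxy)-2-[3-(PMB-oxy)prop-1-en-2-yl]hex-5-ene-2,3-diol | C=C(COCc1ccc(OC)cc1)[C@@](O)(CO[Si](c1ccccc1)(c1ccccc1)C(C)(C)C)[C@@H](O)CC=C | intermediate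
13 | (1R,2S)-1-[(TBDPS-oxy)methyl]-5-[(PMB-oxy)methyl]cyclopent-4-ene-1,2-diol | COc1ccc(COCC2=CC[C@H](O)[C@]2(O)CO[Si](c2ccccc2)(c2ccccc2)C(C)(C)C)cc1 | intermediate
14 | (1R,2S)-1-(hydroxymethyl)-5-[(PMB-oxy)methyl]cyclopent-4-ene-1,2-diol | COc1ccc(COCC2=CC[C@H](O)[C@]2(O)CO)cc1 | intermediate
15 | 7,10-O-(di-tert-butylsilylene) derivative of 14, 8-OH free (formed in the flask) | COc1ccc(COCC2=CC[C@@H]3O[Si](C(C)(C)C)(C(C)(C)C)OC[C@]23O)cc1 | intermediate
16 | 7,10-O-(di-tert-butylsilylene)-8-O-trimethylsilyl derivative of 14 | COc1ccc(COCC2=CC[C@@H]3O[Si](C(C)(C)C)(C(C)(C)C)OC[C@]23O[Si](C)(C)C)cc1 | intermediate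
17 | allylic alcohol: cyclopentene with CH2OH (C1) on C9, 7,10-silylene, 8-OSiMe3 | OCC1=CC[C@@H]2O[Si](C(C)(C)C)(C(C)(C)C)OC[C@]12O[Si](C)(C)C | intermediate
18 | (7S,8R)-cyclopent-1-enecarbaldehyde, 7,10-O-(di-tert-butylsilylene) β, 8-OSiMe3 α | O=CC1=CC[C@@H]2O[Si](C(C)(C)C)(C(C)(C)C)OC[C@]12O[Si](C)(C)C | intermediate
19 | ethyl vinyl ether | C=COCC | starting material
20 | (3R,5R,7S,8R)-3-ethoxy-3,4-dihydropyran cycloadduct, enol ether C1=C9, H5 β, 3-OEt α | CCO[C@H]1C[C@H]2C[C@@H]3O[Si](C(C)(C)C)(C(C)(C)C)OC[C@]3(O[Si](C)(C)C)C2=CO1 | intermediate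
21 | 4H-pyran with C1=C9 and C3=C4 enol ethers, H5 β | C1=C[C@H]2C[C@@H]3O[Si](C(C)(C)C)(C(C)(C)C)OC[C@]3(O[Si](C)(C)C)C2=CO1 | intermediate
22 | C4 dimethyliminiomethyl 4H-pyran chloride (formed in the flask) | C[N+](C)=CC1=COC=C2[C@@H]1C[C@@H]3O[Si](C(C)(C)C)(C(C)(C)C)OC[C@]23O[Si](C)(C)C.[Cl-] | intermediate
23 | 4-formyl-4H-pyran, C1=C9 retained, H5 β | O=CC1=COC=C2[C@@H]1C[C@@H]3O[Si](C(C)(C)C)(C(C)(C)C)OC[C@]23O[Si](C)(C)C | intermediate
24 | (1R,5S,7S,8R,9S)-lactol: 1β-OH, C3=C4–CHO, H5 and H9 β, 8α-OH, 7,10-silylene | O=CC1=CO[C@@H](O)[C@H]2[C@@H]1C[C@@H]3O[Si](C(C)(C)C)(C(C)(C)C)OC[C@]23O | intermediate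
25 | 1β-O-isovaleryl derivative of 24 (1S,5S,7S,8R,9S) | CC(C)CC(=O)O[C@@H]1OC=C(C=O)[C@H]2C[C@@H]3O[Si](C(C)(C)C)(C(C)(C)C)OC[C@]3(O)[C@@H]12 | intermediate
26 | 1β-O-isovaleryl 4-formyl 7β,8α,10-triol | CC(C)CC(=O)O[C@@H]1OC=C(C=O)[C@H]2C[C@H](O)[C@](O)(CO)[C@@H]12 | intermediate
27 | 10-O-TBS ether of 26 | CC(C)CC(=O)O[C@@H]1OC=C(C=O)[C@H]2C[C@H](O)[C@](O)(CO[Si](C)(C)C(C)(C)C)[C@@H]12 | intermediate
28 | p-coumaric acid | OC(=O)/C=C/c1ccc(O)cc1 | starting material
29 | tert-butyldimethylsilyl (E)-4-(TBS-oxy)cinnamate (formed in the flask) | CC(C)(C)[Si](C)(C)OC(=O)/C=C/c1ccc(O[Si](C)(C)C(C)(C)C)cc1 | intermediate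
30 | (E)-4-(tert-butyldimethylsilyloxy)cinnamic acid | OC(=O)/C=C/c1ccc(O[Si](C)(C)C(C)(C)C)cc1 | intermediate
31 | (E)-4-(TBS-oxy)cinnamic 2,4,6-trichlorobenzoic anhydride (formed in the flask) | O=C(/C=C/c1ccc(O[Si](C)(C)C(C)(C)C)cc1)OC(=O)c1c(Cl)cc(Cl)cc1Cl | intermediate
32 | 7-O-[(E)-4-(TBS-oxy)cinnamoyl]-10-O-TBS-1β-O-isovaleryl 4-formyl aglycone | CC(C)CC(=O)O[C@@H]1OC=C(C=O)[C@H]2C[C@H](OC(=O)/C=C/c3ccc(O[Si](C)(C)C(C)(C)C)cc3)[C@](O)(CO[Si](C)(C)C(C)(C)C)[C@@H]12 | intermediate
33 | 11-oxo-luzonoid A | CC(C)CC(=O)O[C@@H]1OC=C(C=O)[C@H]2C[C@H](OC(=O)/C=C/c3ccc(O)cc3)[C@](O)(CO)[C@@H]12 | intermediate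
34 | luzonoid A (1S,5S,7S,8R,9S) | CC(C)CC(=O)O[C@@H]1OC=C(CO)[C@H]2C[C@H](OC(=O)/C=C/c3ccc(O)cc3)[C@](O)(CO)[C@@H]12 | target

## Step count and risks

Total step count: 23. Longest linear sequence: 21 steps (steps 1, 2, 4 to 19 and 21 to 23, from L-erythrulose).

Steps most likely to fail:

Step 13, poor facial selectivity. The vinyl ether may bond to C5 on both faces, because the angular 8-silyloxy group sits on the α face that C4 must use, and the hindered enal may react slowly. The fallback sets out from 18 and comes back at 20. Stereocontrol is handed from the substrate to the reagent: 18 and 19 are combined under a chiral Lewis acid, the chromium chloride complex (trivalent chromium, 5 mol%, 4 Å sieves, neat vinyl ether, rt) of the tridentate Schiff base from cis-1-amino-2-indanol and 3-(1-adamantyl)-5-methylsalicylaldehyde. The ligand enantiomer that reinforces the substrate bias is used. This catalyst class is known to impose its own facial preference on cyclopent-1-enecarbaldehydes with ethyl vinyl ether and should give the endo adduct 20 directly.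

Step 14, competing ionisation. The silyl triflate may also ionise the allylic C8–O bond next to the C1=C9 enol ether (Ferrier-type loss of the silyloxy group), or the 4H-pyran may decompose on isolation. The fallback sets out from 20 and comes back at 23. C4 is formylated without a free 4H-pyran and without silyl triflate: acetal 20 is treated directly with [Me2N=CHCl]Cl and 2,6-lutidine in CH2Cl2 at 0 °C (Vilsmeier formylation of an acetal to a β-alkoxy acrolein). The enol ether that forms from the acetal in the flask is trapped at once as iminium salt 22, which is hydrolysed to 23.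

Step 23, acyl loss or migration in the last step. With the C10 hydroxyl and the phenol free, the basic borohydride medium may shift the coumarate from O7 to O10 or cleave the acyloxy acetal at C1. Once the conjugating aldehyde is gone the product is also acid-labile, since 8-OH can add to C3. The fallback sets out from 32 and comes back at 34, with the order of the last two operations exchanged. Compound 32, which has no free primary hydroxyl or phenol, is reduced first (NaBH4, CeCl3·7H2O, MeOH/THF, −78 °C) to the 11-hydroxy bis-silyl ether F1. F1 is then desilylated under buffered, non-acidic fluoride conditions (Bu4NF/AcOH 1:1, THF, 0 °C) to 34.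

Further compounds
F0 | step 13 | none | none
F0 | step 14 | none | none
F1 | step 23 | 11-hydroxy bis-silyl ether: 7-O-[(E)-4-(TBS-oxy)cinnamoyl]-10-O-TBS-1β-O-isovaleryl aglycone with C11 CH2OH | CC(C)CC(=O)O[C@@H]1OC=C(CO)[C@H]2C[C@H](OC(=O)/C=C/c3ccc(O[Si](C)(C)C(C)(C)C)cc3)[C@](O)(CO[Si](C)(C)C(C)(C)C)[C@@H]12
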